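The flasks are read at 2.5 d, 3.00 times the last reading of the south-west run, so each answer lies beyond the data.

| setting | south-west | theta | delta | beta | alpha | epsilon |
|---|---|---|---|---|---|---|
| starting complex | 46 mM | 60 mM | 46 mM | 100 mM | 46 mM | 200 mM |
| incoming ligand | 92 mM | 92.0 mM | 60.0 mM | 92.0 mM | 92.0 mM | 150 mM |
| protic impurity | 1 mM | 0.920 mM | 4.00 mM | 0.920 mM | 0.920 mM | 0.920 mM |
| temperature | 100 °C | 70 °C | 60 °C | 80 °C | 100 °C | 115 °C |
| remark | run made earlier |  |  |  |  |  |
| time |  | 2.5 d | 2.5 d | 2.5 d | 2.5 d | 2.5 d |

south-west run (percent of the starting complex charged)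

| time / h | complex with one exchanged / % | starting complex / % |
|---|---|---|
| 2.50 | 6.5 | 90.9 |
| 8.00 | 17.6 | 79.1 |
| 15.0 | 28.7 | 68.3 |
| 20.0 | 33.9 | 63.0 |

(readings scatter by 0.5 percentage points)

- ranking by amount of complex with one exchanged, in percent of the starting complex charged, from high to low, at 2.5 d (theta / delta / beta / alpha / epsilon)
- the amount of complex with one exchanged, in percent of the starting complex charged of the flask you put first, at 2.5 d
- the amount of complex with one exchanged, in percent of the starting complex charged of the flask you put last, at 2.5 d

- the numbers in the tables scatter by 0.5 percentage points (one standard deviation)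
- the earlier runs do not show what temperature does; that part of a forecast is a guess
- no earlier run changes the charge of incoming ligand; that part of a forecast is a guess
- no earlier run changes the charge of protic impurity; that part of a forecast is a guess

Write M for the starting complex, X for the incoming ligand, Ma for the complex with one exchanged and L for the leaving ligand, one released per exchange. Two chemists dispute what these flasks are.

The first holds a clock. In the south-west run, Ma reads 6.5% at 2.50 h, so the exchange time τ, the time to full conversion at that first pace, is 38.5 h. With first-order decay on that time, this chemist reckons alpha at 79.0%. Heat simply runs the clock faster, so this chemist puts epsilon first, since it is the hottest flask.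

The second holds a ceiling: the exchange also runs back. At 15.0 h in the south-west run, taking L equal to Ma, the products over the reactants read 0.0704. At 20.0 h they read 0.110. At fixed temperature, this mass-action quotient Q, [Ma][L] over [M][X], climbs in a single reversible exchange until it meets the equilibrium constant K, then stands. I back this view, but the reading gives me a floor for K and no more. Temperature is a guess for both chemists.

The forecast takes the ceiling side, with K about 0.5. It ranks alpha > epsilon > beta > theta > delta, with 53% on top and 2% at the bottom. Of epsilon it says: “Epsilon is hot enough to equilibrate”.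

The simulation gives alpha > beta > theta > epsilon > delta, with alpha at 38.9%, epsilon at 12.1% and delta at 6.40%. The forecast's top is 14 percentage points too high. Alpha also stands lower than the clock's 79.0%, and epsilon stands lower than alpha, so the dispute goes to the ceiling.

    starting complex + incoming ligand ⇌ leaving ligand + complex with one exchanged (K = 0.280, k = 0.310 M⁻¹ h⁻¹, Ea = 70.0 kJ mol⁻¹, ΔH = −65.0 kJ mol⁻¹)
    complex with one exchanged + incoming ligand ⇌ leaving ligand + complex with two exchanged (K = 0.970, k = 0.0450 M⁻¹ h⁻¹, Ea = 91.0 kJ mol⁻¹, ΔH = −42.0 kJ mol⁻¹)
    complex with two exchanged + incoming ligand ⇌ leaving ligand + complex with three exchanged (K = 0.360, k = 1.10 M⁻¹ h⁻¹, Ea = 97.0 kJ mol⁻¹, ΔH = −22.0 kJ mol⁻¹)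
    complex with three exchanged + incoming ligand ⇌ leaving ligand + complex with four exchanged (K = 0.330, k = 0.110 M⁻¹ h⁻¹, Ea = 82.0 kJ mol⁻¹, ΔH = 48.0 kJ mol⁻¹)
    protic impurity + starting complex → quenched substrate (k = 110 M⁻¹ h⁻¹, Ea = 74.0 kJ mol⁻¹)
    (constants at 100 °C)

In alpha, Q stands at 0.275, close to the first exchange's constant, 0.28 at 100 °C. In epsilon, at 115 °C, Q stands lower, at 0.125, and Ma is still 10.7% at 25.0 d. The clock has its region in delta, where Q is 0.00391, the half-life of M by the forward rate of the first exchange alone is 25 d, far longer than the 2.5 d of reading, and Ma climbs to 39.6% by 25.0 d.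

The data are simulated with made-up constants, and the scatter is random.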